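**Plan**
- Retrosynthesis: the C8–prenyl bond is cut first (back to a 1,1-dimethylallyl ether on O7), then C4–C4a of ring C, then the O1–C2 ether bond, and last the C3–aryl bond, which leads to diethyl malonate and 6-bromo-2,2-dimethylchroman.
- Enabling feature: C3 lies between two oxygenated one-carbon units, C2 (OCH2) and C4 (C=O), so it is the central carbon of a prochiral 2-arylpropane-1,3-diol. C4a of ring A is para to O7 and ortho to O1, the position at which a resorcinol diether is acylated most readily.
- Forward: the dimethylchroman (ring B with its fused pyran) is bought intact. The three-carbon chain is attached to it, its two arms are differentiated, ring A is joined to the C2 arm as an aryl ether, ring C is closed by acylation of ring A, and the prenyl group is finally moved from O7 to C8.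
- Stereochemistry: the single stereocentre C3 (R) comes from lipase differentiation of the two enantiotopic CH2OH groups. It travels as an alcohol and an acid, becomes enolisable only when the ketone forms in the ring closure, and meets no base afterwards.

Key step: step 7

Assumption: porcine pancreatic lipase is taken to acetylate the same enantiotopic arm as in other 2-arylpropane-1,3-diols, giving the (R)-monoacetate; the configuration would be confirmed at the monoacetate stage before going on.

**Step 1**
Reactants: 1 6-bromo-2,2-dimethylchroman; 2 diethyl malonate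
Product: 3 diethyl 2-(2,2-dimethylchroman-6-yl)malonate
Conditions: Pd(dba)2 (2 mol%), P(t-Bu)3 (4 mol%), K3PO4, toluene, 70 °C
Reagents that add atoms: none
Why: Palladium-catalysed α-arylation of a malonate (Hartwig type), in which the electron-rich aryl bromide adds oxidatively to zerovalent palladium carrying the bulky phosphine and the aryl–palladium malonate enolate eliminates reductively; the mono-arylated malonate is too hindered to react a second time.

**Step 2**
Reactants: 3 diethyl 2-(2,2-dimethylchroman-6-yl)malonate
Product: 4 2-(2,2-dimethylchroman-6-yl)propane-1,3-diol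
Conditions: LiAlH4, THF, 0 °C → rt (malonate added to the hydride); H2O quench
Reagents that add atoms: none
Why: Hydride reduction of both esters to primary alcohols, the standard entry to 2-arylpropane-1,3-diols; inverse addition at 0 °C keeps reduction ahead of enolisation of the arylmalonate.

**Step 3**
Reactants: 4 2-(2,2-dimethylchroman-6-yl)propane-1,3-diol
Product: 5 (R)-3-hydroxy-2-(2,2-dimethylchroman-6-yl)propyl acetate
Conditions: porcine pancreatic lipase (PPL), vinyl acetate (neat), 25 °C, stopped when the diol is consumed
Reagents that add atoms: vinyl acetate, C=COC(C)=O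
Why: Lipase-catalysed enantiotopic-group-selective transesterification (desymmetrisation of a prochiral diol) with an irreversible acyl donor, in which the enzyme acetylates one CH2OH arm and so sets C3 as R, while slow second acetylation of the minor antipode should raise the enantiomeric purity further.

**Step 4**
Reactants: 5 (R)-3-hydroxy-2-(2,2-dimethylchroman-6-yl)propyl acetate; 6 3-(benzyloxy)phenol
Product: 7 (R)-3-[3-(benzyloxy)phenoxy]-2-(2,2-dimethylchroman-6-yl)propyl acetate
Conditions: PPh3, DIAD (added last), THF, 0 °C → rt
Reagents that add atoms: none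
Why: Mitsunobu etherification, in which the primary alkoxyphosphonium ion is displaced at CH2 by the phenoxide without touching C3, and the cold, essentially neutral medium should keep the acetate from migrating to the neighbouring oxygen, which would racemise the compound.

**Step 5**
Reactants: 7 (R)-3-[3-(benzyloxy)phenoxy]-2-(2,2-dimethylchroman-6-yl)propyl acetate
Product: 8 (S)-3-[3-(benzyloxy)phenoxy]-2-(2,2-dimethylchroman-6-yl)propan-1-ol
Conditions: K2CO3 (0.2 equiv), MeOH, 0 °C → rt
Reagents that add atoms: none
Why: Base-catalysed transesterification (methanolysis of an acetate); with the other arm now an aryl ether no acyl migration is possible and C3 carries no acidic hydrogen, so the descriptor changes only through the priority rules.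

**Step 6**
Reactants: 8 (S)-3-[3-(benzyloxy)phenoxy]-2-(2,2-dimethylchroman-6-yl)propan-1-ol
Product: 10 (R)-3-[3-(benzyloxy)phenoxy]-2-(2,2-dimethylchroman-6-yl)propanoic acid, via aldehyde 9 (not isolated)
Conditions: TEMPO (2,2,6,6-tetramethylpiperidin-1-oxyl, 0.2 equiv), PhI(OAc)2 (2.2 equiv), MeCN/H2O 1:1, rt
Reagents that add atoms: water, O
Why: Oxoammonium-mediated oxidation (TEMPO/PhI(OAc)2) takes the alcohol to the aldehyde and its hydrate on to the acid in one pot, so the α-aryl aldehyde is short-lived in a weakly acidic medium and should neither epimerise nor lose aryloxide by β-elimination, and no active chlorine is present to attack the electron-rich rings.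

**Step 7**
Reactants: 10 (R)-3-[3-(benzyloxy)phenoxy]-2-(2,2-dimethylchroman-6-yl)propanoic acid
Product: 12 (R)-7-(benzyloxy)-3-(2,2-dimethylchroman-6-yl)chroman-4-one, via acid chloride 11 (not isolated)
Conditions: (COCl)2, DMF (cat.), CH2Cl2, 0 °C → rt; evaporate; SnCl4 (1.1 equiv), CH2Cl2 (dilute), −78 → −40 °C; cold 1 M HCl
Reagents that add atoms: none
Why: Oxalyl chloride with catalytic DMF gives acid chloride 11 without base, and SnCl4 then polarises the C–Cl bond so that the acyl carbon is attacked by C4a of the resorcinol diether ring and the arenium ion loses HCl, which is an intramolecular Friedel–Crafts acylation, the standard closure of 3-aryloxypropanoic acids to chroman-4-ones. Ring C closes as a six-membered ring by attack of an arene carbon on the acyl carbon with the C=O bond left outside the new ring (6-exo-trig on the acyl chloride–SnCl4 complex). No stereocentre is created; C3 is carried over unchanged because until this moment it is the α-carbon of an acid derivative and no base is present that could lead to a ketene or an enolate. The step needs regioselectivity for the ring carbon para to the benzyloxy group over the carbon between the two oxygens: both are ortho to O1, but the first is unhindered and para-activated whereas the second is flanked by two substituents. It also needs the new ketone not to enolise and the acyl group not to lose CO to the p-alkoxybenzylic cation, which the mild Lewis acid (a tight complex instead of a free acylium ion), the low temperature, the short contact time and the cold acidic quench should secure.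

**Step 8**
Reactants: 12 (R)-7-(benzyloxy)-3-(2,2-dimethylchroman-6-yl)chroman-4-one
Product: 13 (R)-7-hydroxy-3-(2,2-dimethylchroman-6-yl)chroman-4-one
Conditions: H2 (1 atm), Pd/C (10% palladium on carbon), EtOAc, rt
Reagents that add atoms: none
Why: Catalytic hydrogenolysis of a benzyl aryl ether under neutral conditions, which should leave the aryl ketone, the chroman ether and the base-sensitive C3 untouched at atmospheric pressure in a non-acidic solvent.

**Step 9**
Reactants: 14 2-methylbut-3-en-2-ol
Product: 16 tert-butyl (2-methylbut-3-en-2-yl) carbonate, via lithium alkoxide 15 (not isolated)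
Conditions: n-BuLi, THF, −78 → 0 °C; Boc2O, 0 °C → rt; H2O
Reagents that add atoms: di-tert-butyl dicarbonate, CC(C)(C)OC(=O)OC(=O)OC(C)(C)C
Why: O-Alkoxycarbonylation of a tertiary lithium alkoxide with Boc2O, the usual preparation of tertiary allylic tert-butyl carbonates.

**Step 10**
Reactants: 13 (R)-7-hydroxy-3-(2,2-dimethylchroman-6-yl)chroman-4-one; 16 tert-butyl (2-methylbut-3-en-2-yl) carbonate
Product: 17 (R)-3-(2,2-dimethylchroman-6-yl)-7-[(2-methylbut-3-en-2-yl)oxy]chroman-4-one
Conditions: Pd(PPh3)4 (2 mol%), 16 (1.2 equiv), THF, 0 °C, stopped before the phenol is exhausted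
Reagents that add atoms: none
Why: Tsuji–Trost O-allylation under neutral conditions, in which zerovalent palladium ionises the carbonate to the 1,1-dimethyl-π-allyl complex, the tert-butoxide released with CO2 is quenched at once by the acidic 4-acylphenol, and the phenoxide attacks the more substituted allyl terminus at 0 °C to give the tertiary ether; keeping the carbonate near one equivalent means no alkoxide outlives the phenol to deprotonate C3.

**Step 11**
Reactants: 17 (R)-3-(2,2-dimethylchroman-6-yl)-7-[(2-methylbut-3-en-2-yl)oxy]chroman-4-one
Product: 19 (R)-7-hydroxy-3-(2,2-dimethylchroman-6-yl)-8-(3-methylbut-2-en-1-yl)chroman-4-one (CNP0139927.1), via dienone 18 (not isolated)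
Conditions: Eu(fod)3 (10 mol%), CHCl3 (acid-free), 50 °C
Reagents that add atoms: none
Why: Lewis-acid-catalysed aromatic Claisen rearrangement, a [3,3]-sigmatropic shift that turns the 1,1-dimethylallyl ether into a 3,3-dimethylallyl (prenyl) group on the ortho carbon and is expected to favour C8, the ortho position also ortho to O1, as is general for 7-allyloxy-chromanones and -coumarins; dienone 18 then tautomerises to the phenol, and the gentle, base-free conditions should leave C3 intact.

**Compound list**
1 | 6-bromo-2,2-dimethylchroman | CC1(C)CCc2cc(Br)ccc2O1 | starting material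
2 | diethyl malonate | CCOC(=O)CC(=O)OCC | starting material
3 | diethyl 2-(2,2-dimethylchroman-6-yl)malonate | CCOC(=O)C(C(=O)OCC)c1ccc2c(c1)CCC(C)(C)O2 | intermediate
4 | 2-(2,2-dimethylchroman-6-yl)propane-1,3-diol | OCC(CO)c1ccc2c(c1)CCC(C)(C)O2 | intermediate
5 | (R)-3-hydroxy-2-(2,2-dimethylchroman-6-yl)propyl acetate | CC(=O)OC[C@@H](CO)c1ccc2c(c1)CCC(C)(C)O2 | intermediate
6 | 3-(benzyloxy)phenol | Oc1cccc(OCc2ccccc2)c1 | starting material
7 | (R)-3-[3-(benzyloxy)phenoxy]-2-(2,2-dimethylchroman-6-yl)propyl acetate | CC(=O)OC[C@@H](COc1cccc(OCc2ccccc2)c1)c1ccc2c(c1)CCC(C)(C)O2 | intermediate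
8 | (S)-3-[3-(benzyloxy)phenoxy]-2-(2,2-dimethylchroman-6-yl)propan-1-ol | OC[C@@H](COc1cccc(OCc2ccccc2)c1)c1ccc2c(c1)CCC(C)(C)O2 | intermediate
9 | (R)-3-[3-(benzyloxy)phenoxy]-2-(2,2-dimethylchroman-6-yl)propanal | O=C[C@@H](COc1cccc(OCc2ccccc2)c1)c1ccc2c(c1)CCC(C)(C)O2 | intermediate
10 | (R)-3-[3-(benzyloxy)phenoxy]-2-(2,2-dimethylchroman-6-yl)propanoic acid | OC(=O)[C@@H](COc1cccc(OCc2ccccc2)c1)c1ccc2c(c1)CCC(C)(C)O2 | intermediate
11 | (R)-3-[3-(benzyloxy)phenoxy]-2-(2,2-dimethylchroman-6-yl)propanoyl chloride | ClC(=O)[C@@H](COc1cccc(OCc2ccccc2)c1)c1ccc2c(c1)CCC(C)(C)O2 | intermediate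
12 | (R)-7-(benzyloxy)-3-(2,2-dimethylchroman-6-yl)chroman-4-one | C(c1ccccc1)Oc1ccc2c(c1)OC[C@@H](c1ccc3c(c1)CCC(C)(C)O3)C2=O | intermediate
13 | (R)-7-hydroxy-3-(2,2-dimethylchroman-6-yl)chroman-4-one | Oc1ccc2c(c1)OC[C@@H](c1ccc3c(c1)CCC(C)(C)O3)C2=O | intermediate
14 | 2-methylbut-3-en-2-ol | CC(C)(O)C=C | starting material
15 | lithium 2-methylbut-3-en-2-olate | [Li+].[O-]C(C)(C)C=C | intermediate
16 | tert-butyl (2-methylbut-3-en-2-yl) carbonate | CC(C)(C)OC(=O)OC(C)(C)C=C | intermediate
17 | (R)-3-(2,2-dimethylchroman-6-yl)-7-[(2-methylbut-3-en-2-yl)oxy]chroman-4-one | C=CC(C)(C)Oc1ccc2c(c1)OC[C@@H](c1ccc3c(c1)CCC(C)(C)O3)C2=O | intermediate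
18 | (3R)-3-(2,2-dimethylchroman-6-yl)-8-(3-methylbut-2-en-1-yl)-2,3-dihydro-4H-chromene-4,7(8H)-dione (both configurations at C8) | CC(C)=CCC1C(=O)C=CC2=C1OC[C@@H](c1ccc3c(c1)CCC(C)(C)O3)C2=O | intermediate
19 | (R)-7-hydroxy-3-(2,2-dimethylchroman-6-yl)-8-(3-methylbut-2-en-1-yl)chroman-4-one (CNP0139927.1) | CC(C)=CCc1c(O)ccc2c1OC[C@@H](c1ccc3c(c1)CCC(C)(C)O3)C2=O | target

**Step count**
Total steps: 11. Longest linear sequence: 10 steps (steps 1 to 8, 10 and 11, from compound 1); step 9 is a one-step side branch.

**Steps most likely to fail**

Step 7. C3 may be eroded by enolisation of the tin-bound ketone or by loss of HCl from the acid chloride to an aryl ketene. The activated acyl group may lose CO, and some closure may occur at the carbon between the two oxygens. The fallback sets out from 10 and gives up stereoretention in the closure. The acid is cyclised through its mixed anhydride with (CF3CO)2O in CH2Cl2 at room temperature to racemic 7-(benzyloxy)-3-(2,2-dimethylchroman-6-yl)chroman-4-one F1. C3 is then reset by asymmetric transfer hydrogenation with dynamic kinetic resolution (RuCl(p-cymene)[(R,R)-TsDPEN], HCO2H/Et3N, rt). The amine racemises C3 continuously while one enantiomer is reduced faster, and this should give cis-(3R,4R)-7-(benzyloxy)-3-(2,2-dimethylchroman-6-yl)chroman-4-ol F2; the catalyst antipode is chosen on the usual aryl ketone model. Base-free re-oxidation with Dess–Martin periodinane in CH2Cl2 comes back to the route at 12.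

Step 3. The lipase may discriminate the two enantiotopic arms insufficiently or acetylate the opposite arm, and the acetyl group may migrate between the two oxygens during handling of the monoacetate. The fallback sets out from 4, which is peracetylated (Ac2O, pyridine, DMAP) to 2-(2,2-dimethylchroman-6-yl)propane-1,3-diyl diacetate F3. One acetate is then removed by lipase-catalysed hydrolysis in pH 7 phosphate buffer. Because the enzyme hydrolyses the same arm that it would otherwise acylate, this mode gives the antipodal monoacetate series and a second, independent chance of high selectivity. Whichever enzyme (PPL or Burkholderia cepacia lipase) and mode gives the R compound is adopted, and the route is rejoined at 5.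

Step 11. The allyl group may migrate to C6 in competition with C8. The Lewis acid may ionise the tertiary allyl–oxygen bond, and O7–H may add across the new prenyl double bond to give a chroman. The fallback sets out from 13 and avoids the rearrangement altogether. Iodination with NIS in MeCN at 0 °C, at the ring-A carbon ortho to both O7 and O1, should give (R)-7-hydroxy-8-iodo-3-(2,2-dimethylchroman-6-yl)chroman-4-one F4. Base-free Stille coupling with tributyl(3-methylbut-2-en-1-yl)stannane (Pd(PPh3)4, DMF, 80 °C) then joins the tin-bearing CH2 to C8 and comes back to the route at 19; steps 9 and 10 are then not needed.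

**Further compounds**
F1 | step 7 | racemic 7-(benzyloxy)-3-(2,2-dimethylchroman-6-yl)chroman-4-one | C(c1ccccc1)Oc1ccc2c(c1)OCC(c1ccc3c(c1)CCC(C)(C)O3)C2=O
F2 | step 7 | cis-(3R,4R)-7-(benzyloxy)-3-(2,2-dimethylchroman-6-yl)chroman-4-ol | C(c1ccccc1)Oc1ccc2c(c1)OC[C@@H](c1ccc3c(c1)CCC(C)(C)O3)[C@H]2O
F3 | step 3 | 2-(2,2-dimethylchroman-6-yl)propane-1,3-diyl diacetate | CC(=O)OCC(COC(C)=O)c1ccc2c(c1)CCC(C)(C)O2
F4 | step 11 | (R)-7-hydroxy-8-iodo-3-(2,2-dimethylchroman-6-yl)chroman-4-one | Oc1ccc2c(c1I)OC[C@@H](c1ccc3c(c1)CCC(C)(C)O3)C2=O
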